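Atoms carry germacrane numbering throughout (ring C1–C10, C14 on C10, C15 on C4, lactone O6–C12, C13 on C11).

## Analysis of the target

Target 27 is a germacranolide: a ten-membered carbocycle fused at C6–C7 to an α,β-unsaturated γ-lactone (C7=C11, O6–C12), with an acetoxymethyl group (C13) on C11 and a tiglate on O8. It carries two trans-trisubstituted epoxides, C1–C10 and C4–C5. The six stereocentres are (1R,4R,5R,6S,8S,10R). Both epoxides correspond to (E)-alkenes attacked on the outer face of a crown-like ring with C14 and C15 syn, and O6 and O8 are cis. C7 is trigonal, so C6 and C8 are related only across an sp2 carbon. The sensitive groups are the two epoxides (acid, transannular attack in the ten-membered ring), H6 (γ-hydrogen of the butenolide next to the C5 epoxide carbon, so base can open the epoxide), the two allylic esters, and the tiglate geometry. The synthesis is hard because a ten-membered ring with defined alkene and epoxide geometry must be closed, C4 to C8 are all oxygenated, and O6 and O8 must be told apart. The strategy rests on one feature: C6–C7–C8 is a 1,3-dihydroxyacetone unit with cis oxygens and can be carried as a cis-4,6-disubstituted 2,2-dimethyl-1,3-dioxan-5-one. C8 is then an enolate carbon and C9–C10(CH3)=C1 is an allyl group on it, so C8–C9 is an enolate–allyl bond.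

## Retrosynthetic reasoning

**27 ⇒ 26 (the two C–O bonds of the 1,10-epoxide).** The C1=C10 alkene is removed last because it is the allyl unit the ring closure needs. In 26 it is the only electron-rich alkene, and outer-face attack on the (E)-cyclodecene with syn methyl groups should give the (1R,10R) epoxide.

**26 ⇒ 24 ⇒ 23 (C13–O and the C7=C11 position, then C7–C11).** The primary acetate and the tetrasubstituted butenolide alkene come from the tertiary allylic alcohol 24 by acetylation and 1,3-shift of the acetate. 24 comes from the acrylate 23 by addition of C11 to the C7 ketone. This uses the ketone of the dihydroxyacetone unit directly and brings C11–C13 in as one three-carbon piece with C13 already set up for oxygenation; the C7 carbinol centre is transient.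

**23 ⇒ 22 ⇒ 19 ⇒ 18 (two ester C–O bonds, then the acetal).** O8 is flanked by a methylene and O6 by the epoxide carbon, so the tiglate from 20 goes on first and the acrylate second. Diol 19 is the hydrolysed acetonide 18.

**18 ⇒ 17 (C8–C9).** This bond is cut because it is the only ring bond joining an enolisable carbon to an allyl terminus. Reconnecting C9 to the C7 enol oxygen through a carbonate gives the twelve-membered allyl enol carbonate 17. The forward reaction must ionise the allyl carbonate, lose the carbonate carbon, bond C8 to C9 (not to C1), keep the (E)-alkene and set C8 cis to C6. The gain is that the ten-membered ring is closed by contraction of a larger, easier ring, and C7 arrives as a ketone.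

**17 ⇒ 15 ⇒ 14 (enol O–C(=O), then C9 O–C(=O)).** The carbonate bridge is cut at the enol oxygen. The forward step is an intramolecular O-acylation of the C8-side enolate by the alkoxycarbonyl imidazole 15, made from the allylic alcohol 14. Both ways of acylating the enolate (O or C) would give a twelve-membered ring that furnishes the same enolate–allyl pair, so this cut is tolerant.

**14 ⇒ 13 ⇒ 12 ⇒ 11 (C5–O of the epoxide; silyl groups).** The epoxide is cut at C5–O. In the forward sense the tertiary C4 oxygen displaces an activated C5 hydroxyl with inversion, so the trans-epoxide (4R,5R) needs the anti-diol (4R,5S) of 12. The two silyl groups are chosen so that the tertiary one leaves first.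

**11 ⇒ 9 + 10 (C5–C6).** An aldol bond between the dioxanone 10 and the α-silyloxy aldehyde 9 sets C5 and C6 together. The required (5S,6R) anti-adduct is the one an (R)-configured amino acid catalyst gives, and it is also the Felkin–Anh product of 9, so catalyst and substrate agree.

**9 ⇒ 8 ⇒ 7 ⇒ 6 ⇒ 4 + 5 ⇒ 2 ⇒ 1.** C4 with its methyl group and oxygen is the carbinol carbon of (R)-linalool 1. Extending the chain first and ozonising the vinyl group afterwards is not viable, because the trisubstituted C1=C10 alkene would be cleaved before the vinyl group. Therefore both alkenes of the silyl ether 2 are cleaved at once to dialdehyde 4, and the two aldehydes are told apart by hindrance. Only the unhindered one meets ylide 5. Reduction, silylation of the allylic hydroxyl and reoxidation then give 9.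

## Alternatives that were turned down

**Alternative 1:** The cut removes C6–C7, C11–C12 and C12–O6 at once and leads to the acyclic dienyl ynal A1. A low-valent metal (Cp2Ti(PMe3)2, divalent titanium, under CO, or Ru3(CO)12) would join the C6 aldehyde, the C7≡C11 alkyne and CO to give trienolide A2, carbocycle and butenolide together.
- For it: three bonds and two rings in one operation, and the butenolide arrives complete with the C13 oxygen. No Morita–Baylis–Hillman step and no differentiation of O6 and O8 are needed. On step economy it is clearly stronger than the chosen route.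
- Against it: this carbonylative coupling works where the tether gives a five- or six-membered ring next to the metallacycle. Here the tether must become a ten-membered ring with two (E)-alkenes, the aldehyde is a conjugated enal, and only the distant C8 silyloxy group could control C6. Both epoxides would then be made on a triene, so five stereocentres rest on ring conformation alone.
- Comparison: the chosen strategy gives up the bond count. In return it closes the ten-membered ring from a preformed twelve-membered ring inside an ion pair, with C4, C5 and C6 already fixed by the chiral pool and a catalyst.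

**Alternative 2:** The cut is C7–C8, made by breaking O8–C13 in the thirteen-membered α-stannyl allyl ether A3. Tin–lithium exchange with n-BuLi at C8 would start a [2,3]-Wittig shift that contracts the ring to dienol A4.
- For it: it is also a ring contraction, and [2,3]-shifts of large cyclic allyl ethers to ten-membered carbocycles are better documented than the palladium contraction. It delivers O8 free and O6 silylated, a differentiation the chosen route has to earn by selective acylation in step 15. On both points it is stronger.
- Against it: it creates a C7 stereocentre the target does not have. C11–C13 arrive at the wrong oxidation level, so alkene migration to C7=C11, oxidation of C12 to the lactone carbonyl and exchange of protecting groups must follow. n-BuLi excludes epoxides, which again come last on a diene. A3 needs a macrocyclic etherification with a configurationally defined α-alkoxystannane.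
- Comparison: the chosen route has C7 as a ketone from the start (18), which is what the butenolide annulation needs, and has the 4,5-epoxide in place before ring closure.

**Alternative 3:** The cut is C5–C6 and leads to the silyloxyfuran aldehyde A5, which already holds the butenolide carbons, the C13 silyl ether and the tiglate. A Lewis acid (BF3·OEt2 or MgBr2·OEt2) would make furan carbon C6 add to the C5 aldehyde and give the ten-membered hydroxy butenolide A6.
- For it: it is the most convergent plan, the butenolide is never built on the ring, and the endgame is short (epoxide closure, C1=C10 epoxidation). On endgame length it is stronger than the chosen route.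
- Against it: the ten-membered ring must be closed directly by an aldol at a neopentyl aldehyde, with no template. C5 and C6 form together in a medium-ring transition state with no catalyst control. The Lewis acid meets a tertiary silyl ether and an allylic ester. The later C5 activation takes place next to the acidic γ-hydrogen of the butenolide.
- Comparison: the chosen route forms the same C5–C6 bond between two small partners under catalyst control (step 7) and leaves the ring closure to a contraction.

Key step: step 13

Assumption: the C7 carbinol centre of 24 and 25 (and of F5, F11, F12) is not controlled and is drawn without configuration, because step 18 removes it; the trioxolane carbons of 3 are mixtures.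

## Route

Step 1
Reactants: 1 (R)-linalool
Product: 2 (3R)-3,7-dimethyl-3-(triethylsilyloxy)octa-1,6-diene
Conditions: Et3SiOTf, 2,6-lutidine, CH2Cl2, −78 → 0 °C
Reagents that add atoms: triethylsilyl trifluoromethanesulfonate, CC[Si](CC)(CC)OS(=O)(=O)C(F)(F)F
Why: Silylation of a hindered tertiary alcohol with a silyl triflate; the ether prevents lactol formation from the hydroxy dialdehyde in step 2 and leaves C4 (R, from the chiral pool) untouched.

Step 2
Reactants: 2 (3R)-3,7-dimethyl-3-(triethylsilyloxy)octa-1,6-diene
Product: 4 (2R)-2-methyl-2-(triethylsilyloxy)pentanedial, via bis-ozonide 3 (not isolated)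
Conditions: O3, CH2Cl2, −78 °C; then PPh3, −78 °C → rt
Reagents that add atoms: ozone, [O-][O+]=O
Why: Ozonolysis with reductive work-up; both alkenes are cleaved on purpose, because ozone attacks the electron-rich trisubstituted alkene before the vinyl group and a selective vinyl cleavage could not be defended; the quaternary C4 cannot epimerise.

Step 3
Reactants: 4 (2R)-2-methyl-2-(triethylsilyloxy)pentanedial; 5 ethyl 2-(triphenylphosphoranylidene)propanoate
Product: 6 ethyl (2E,6R)-2,6-dimethyl-7-oxo-6-(triethylsilyloxy)hept-2-enoate
Conditions: 1.0 equiv of 5, CH2Cl2, 0 °C → rt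
Reagents that add atoms: none
Why: Wittig olefination with a stabilised α-branched ylide, which should give the (E)-enoate and should react only with the unhindered C1 aldehyde, the C5 aldehyde being neopentyl-like and flanked by the silyloxy group.

Step 4
Reactants: 6 ethyl (2E,6R)-2,6-dimethyl-7-oxo-6-(triethylsilyloxy)hept-2-enoate
Product: 7 (2E,6R)-2,6-dimethyl-6-(triethylsilyloxy)hept-2-ene-1,7-diol
Conditions: i-Bu2AlH (4 equiv), CH2Cl2, −78 → −20 °C; aq. KNaC4H4O6 work-up
Reagents that add atoms: none
Why: Hydride 1,2-reduction of aldehyde and enoate; the aldehyde level at C5 is given up for two steps so that C9 reaches the alcohol level before any ketone is present.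

Step 5
Reactants: 7 (2E,6R)-2,6-dimethyl-6-(triethylsilyloxy)hept-2-ene-1,7-diol
Product: 8 (2R,5E)-7-(tert-butyldiphenylsilyloxy)-2,6-dimethyl-2-(triethylsilyloxy)hept-5-en-1-ol
Conditions: t-BuPh2SiCl (1.05 equiv), imidazole, CH2Cl2, −20 → 0 °C
Reagents that add atoms: tert-butylchlorodiphenylsilane, CC(C)(C)[Si](Cl)(c1ccccc1)c1ccccc1
Why: Silylation discriminated by sterics: the allylic primary hydroxyl reacts, while the primary hydroxyl next to the quaternary silyloxy carbon should not.

Step 6
Reactants: 8 (2R,5E)-7-(tert-butyldiphenylsilyloxy)-2,6-dimethyl-2-(triethylsilyloxy)hept-5-en-1-ol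
Product: 9 (2R,5E)-7-(tert-butyldiphenylsilyloxy)-2,6-dimethyl-2-(triethylsilyloxy)hept-5-enal
Conditions: Dess–Martin periodinane, CH2Cl2, 0 °C → rt
Reagents that add atoms: none
Why: Dess–Martin oxidation of a primary alcohol to the aldehyde under near-neutral conditions; there is no α-hydrogen, so neither epimerisation nor self-condensation can occur.

Step 7
Reactants: 9 (2R,5E)-7-(tert-butyldiphenylsilyloxy)-2,6-dimethyl-2-(triethylsilyloxy)hept-5-enal; 10 2,2-dimethyl-1,3-dioxan-5-one
Product: 11 (4R)-4-[(1S,2R,5E)-7-(tert-butyldiphenylsilyloxy)-1-hydroxy-2,6-dimethyl-2-(triethylsilyloxy)hept-5-en-1-yl]-2,2-dimethyl-1,3-dioxan-5-one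
Conditions: 10 (2 equiv), (R)-proline (30 mol %), DMF, 4 °C, several days
Reagents that add atoms: none
Why: Proline-catalysed direct aldol reaction of the dioxanone enamine, anti-selective through the hydrogen-bonded chair-like transition state; (R)-proline sets C6 (R) and C5 (S), and this sense agrees with the Felkin–Anh preference of the α-silyloxy aldehyde (silyloxy group anti, attack past the methyl group), so catalyst and C4 reinforce each other.

Step 8
Reactants: 11 (aldol adduct)
Product: 12 (4R)-4-[(1S,2R,5E)-7-(tert-butyldiphenylsilyloxy)-1,2-dihydroxy-2,6-dimethylhept-5-en-1-yl]-2,2-dimethyl-1,3-dioxan-5-one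
Conditions: HF·pyridine, pyridine, THF, 0 °C → rt
Reagents that add atoms: none
Why: Fluoride cleavage of the triethylsilyl ether under buffered, non-basic conditions that should leave the tert-butyldiphenylsilyl ether, the acetonide and the β-hydroxy ketone (no retro-aldol) intact.

Step 9
Reactants: 12 (anti-diol)
Product: 13 (4R)-4-{(2R,3R)-3-[(3E)-5-(tert-butyldiphenylsilyloxy)-4-methylpent-3-en-1-yl]-3-methyloxiran-2-yl}-2,2-dimethyl-1,3-dioxan-5-one
Conditions: PPh3, DIAD, toluene, 0 °C → rt
Reagents that add atoms: none
Why: Mitsunobu cyclodehydration of a vicinal diol: the secondary C5 hydroxyl becomes the oxyphosphonium leaving group and the tertiary C4 oxygen displaces it with inversion, turning the (4R,5S) anti-diol into the (4R,5R) trans-epoxide; the 3-exo closure should outrun β-elimination towards the ketone because no base stronger than the hydrazide is present.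

Step 10
Reactants: 13 (silyl epoxy ketone)
Product: 14 (4R)-4-{(2R,3R)-3-[(3E)-5-hydroxy-4-methylpent-3-en-1-yl]-3-methyloxiran-2-yl}-2,2-dimethyl-1,3-dioxan-5-one
Conditions: Bu4NF, AcOH (1:1), THF, 0 °C → rt
Reagents that add atoms: none
Why: Desilylation with acetic acid-buffered fluoride, chosen because unbuffered fluoride could enolise the ketone towards C6 and open the β,γ-epoxide.

Step 11
Reactants: 14 (hydroxy epoxy ketone)
Product: 15 (2E)-2-methyl-5-{(2R,3R)-2-methyl-3-[(4R)-2,2-dimethyl-5-oxo-1,3-dioxan-4-yl]oxiran-2-yl}pent-2-en-1-yl 1H-imidazole-1-carboxylate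
Conditions: 1,1′-carbonyldiimidazole, CH2Cl2, rt
Reagents that add atoms: 1,1′-carbonyldiimidazole, O=C(n1ccnc1)n1ccnc1
Why: Acylation of the primary allylic alcohol by carbonyldiimidazole gives an isolable alkoxycarbonyl imidazole, an acyl donor that tolerates the ketone and the epoxide.

Step 12
Reactants: 15 (alkoxycarbonyl imidazole)
Product: 17 twelve-membered (E)-allyl enol carbonate (4R,5R,6R; carbonate between O9 and the enol oxygen on C7 of the 2,2-dimethyl-4H-1,3-dioxine), via lithium enolate 16 (not isolated)
Conditions: LiN(SiMe3)2 (1.1 equiv), THF, −78 → 0 °C, slow addition of 15, final 2 mM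
Reagents that add atoms: none
Why: Kinetic deprotonation at the unsubstituted C8 methylene (not at the hindered C6 methine, whose enolate would open the epoxide), then intramolecular O-acylation of the lithium enolate by the alkoxycarbonyl imidazole with loss of imidazolide, as in the intermolecular preparation of allyl enol carbonates; high dilution suppresses oligomers, and any C-acylated isomer (a twelve-membered allyl β-keto ester) would give the same enolate–allyl pair in step 13.

Step 13
Reactants: 17 twelve-membered (E)-allyl enol carbonate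
Product: 18 (4R,5R,6R,8S)-4,5-epoxy-6,8-(isopropylidenedioxy)germacr-1(10)E-en-7-one
Conditions: Pd2(dba)3 (2.5 mol %), PPh3 (12 mol %), THF, 25–40 °C, 5 mM
Reagents that add atoms: none
Why: Zerovalent palladium, formed from Pd2(dba)3 and PPh3, adds to the allylic C9–O bond of 17 and gives a syn-π-allylpalladium cation (C9–C10–C1) paired with the enol carbonate anion, which loses CO2 and leaves the enolate regiodefined at C7–C8. The closest known reaction type is the Tsuji-type decarboxylative allylation of allyl enol carbonates, run here within one molecule so that it contracts the ring. The ten-membered carbocycle closes by attack of C8 on C9 in the endo mode, in which all three allyl carbons become ring atoms; the competing mode is 8-exo attack on C1. Attack on C9 is expected because it is the unsubstituted terminus and the one next to which the enolate is set free, whereas C1 is secondary and would give a strained eight-membered ring. The new stereocentre C8 is controlled by the tether: C9 should reach the enolate face cis to the C6–C5 bond, which lets the dioxanone keep a chair with C5 and C9 equatorial (cis-4,6, the out,out-bicyclo[7.3.1] skeleton), while the trans isomer would need a twist-boat dioxanone. The (E)-C1=C10 geometry is kept if collapse of the ion pair is faster than π–σ–π isomerisation of the allyl unit, which the intramolecular setting favours. No external base is present and only the C8 enolate is formed, so H6 next to the epoxide is not touched; for the same reason C8 has to come out right kinetically, because a later base-mediated epimerisation would also enolise towards C6 and open the epoxide.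

Step 14
Reactants: 18 (ring-contracted ketone)
Product: 19 (4R,5R,6R,8S)-4,5-epoxy-6,8-dihydroxygermacr-1(10)E-en-7-one
Conditions: AcOH/THF/H2O (3:1:1), rt
Reagents that add atoms: none
Why: Acid-catalysed hydrolysis of the 1,3-dioxane acetonide with a weak acid; the trisubstituted epoxide, deactivated at C5 by the neighbouring oxygenated carbons, should survive aqueous acetic acid at room temperature, whereas strong or Lewis acids would provoke transannular attack of the C1=C10 alkene.

Step 15
Reactants: 19 (dihydroxy ketone); 20 tiglic acid
Product: 22 (4R,5R,6R,8S)-4,5-epoxy-6-hydroxy-7-oxogermacr-1(10)E-en-8-yl (2E)-2-methylbut-2-enoate, via mixed anhydride 21 (not isolated)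
Conditions: 20, 2,4,6-trichlorobenzoyl chloride, Et3N, THF, 0 °C; then 19, DMAP, toluene, −20 → 0 °C
Reagents that add atoms: none
Why: Yamaguchi esterification through the mixed anhydride; the bulky acyl donor should take the C8 hydroxyl, flanked by a methylene, in preference to the C6 hydroxyl, which is flanked and deactivated by the epoxide carbon.

Step 16
Reactants: 22 (8-O-tiglate)
Product: 23 (4R,5R,6R,8S)-6-acryloyloxy-4,5-epoxy-7-oxogermacr-1(10)E-en-8-yl (2E)-2-methylbut-2-enoate
Conditions: acryloyl chloride, i-Pr2NEt, CH2Cl2, −78 → −20 °C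
Reagents that add atoms: acryloyl chloride, C=CC(=O)Cl
Why: Acylation of the remaining, more hindered C6 hydroxyl by a small reactive acid chloride at low temperature with a hindered amine, which should keep the α-acyloxy ketone from enolising towards the epoxide.

Step 17
Reactants: 23 (6-O-acrylate)
Product: 24 (4R,5R,6R,8S)-4,5-epoxy-7-hydroxy-8-[(2E)-2-methylbut-2-enoyloxy]germacra-1(10)E,11(13)-dien-12,6-olide
Conditions: DABCO (1 equiv), CH2Cl2, rt
Reagents that add atoms: none
Why: Intramolecular Morita–Baylis–Hillman reaction: the amine adds to the acrylate, the zwitterionic enolate attacks the C7 ketone (activated by two α-acyloxy groups) in a 5-exo-trig closure and the amine is expelled, giving the α-methylene-β-hydroxy-γ-lactone; the new C7 carbinol centre is not controlled and is removed in step 18.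

Step 18
Reactants: 24 (tertiary allylic alcohol)
Product: 26 (4R,5R,6S,8S)-13-acetoxy-4,5-epoxy-8-[(2E)-2-methylbut-2-enoyloxy]germacra-1(10)E,7(11)-dien-12,6-olide, via tertiary acetate 25 (not isolated)
Conditions: Ac2O, DMAP (1.2 equiv), CH2Cl2, 0 °C → rt
Reagents that add atoms: acetic anhydride, CC(=O)OC(C)=O
Why: Acetylation of the tertiary allylic alcohol followed by amine-mediated SN2′–SN2 migration of the acetate (the known isomerisation of Morita–Baylis–Hillman acetates) to the primary position, driven by formation of the tetrasubstituted, conjugated C7=C11 butenolide alkene.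

Step 19
Reactants: 26 (1(10)-ene butenolide)
Product: 27 CNP0251711.1, (1R,4R,5R,6S,8S,10R)-13-acetoxy-1,10:4,5-diepoxy-8-[(2E)-2-methylbut-2-enoyloxy]germacr-7(11)-en-12,6-olide
Conditions: dimethyldioxirane, acetone/CH2Cl2, −20 → 0 °C
Reagents that add atoms: dimethyldioxirane, CC1(C)OO1
Why: Electrophilic epoxidation by a neutral dioxirane at the only electron-rich alkene (tiglate and butenolide alkenes are electron-poor); attack on the outer face of the (E)-cyclodecene in the crown conformer with C14 and C15 syn should give the (1R,10R) trans-epoxide, and no acid is formed that could open the epoxides.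

## Compound list

1 | (R)-linalool | C=C[C@](C)(O)CCC=C(C)C | starting material
2 | (3R)-3,7-dimethyl-3-(triethylsilyloxy)octa-1,6-diene | C=C[C@](C)(O[Si](CC)(CC)CC)CCC=C(C)C | intermediate
3 | bis-ozonide (bis-1,2,4-trioxolane) of 2, mixture at the trioxolane carbons | C[C@@](O[Si](CC)(CC)CC)(CCC1OOC(C)(C)O1)C1OCOO1 | intermediate (not isolated)
4 | (2R)-2-methyl-2-(triethylsilyloxy)pentanedial | O=C[C@](C)(O[Si](CC)(CC)CC)CCC=O | intermediate
5 | ethyl 2-(triphenylphosphoranylidene)propanoate | CCOC(=O)C(C)=P(c1ccccc1)(c1ccccc1)c1ccccc1 | starting material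
6 | ethyl (2E,6R)-2,6-dimethyl-7-oxo-6-(triethylsilyloxy)hept-2-enoate | CCOC(=O)/C(C)=C/CC[C@@](C)(O[Si](CC)(CC)CC)C=O | intermediate
7 | (2E,6R)-2,6-dimethyl-6-(triethylsilyloxy)hept-2-ene-1,7-diol | OC/C(C)=C/CC[C@@](C)(O[Si](CC)(CC)CC)CO | intermediate
8 | (2R,5E)-7-(tert-butyldiphenylsilyloxy)-2,6-dimethyl-2-(triethylsilyloxy)hept-5-en-1-ol | CC(C)(C)[Si](c1ccccc1)(c1ccccc1)OC/C(C)=C/CC[C@@](C)(O[Si](CC)(CC)CC)CO | intermediate
9 | (2R,5E)-7-(tert-butyldiphenylsilyloxy)-2,6-dimethyl-2-(triethylsilyloxy)hept-5-enal | CC(C)(C)[Si](c1ccccc1)(c1ccccc1)OC/C(C)=C/CC[C@@](C)(O[Si](CC)(CC)CC)C=O | intermediate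
10 | 2,2-dimethyl-1,3-dioxan-5-one | CC1(C)OCC(=O)CO1 | starting material
11 | (4R)-4-[(1S,2R,5E)-7-(tert-butyldiphenylsilyloxy)-1-hydroxy-2,6-dimethyl-2-(triethylsilyloxy)hept-5-en-1-yl]-2,2-dimethyl-1,3-dioxan-5-one | CC(C)(C)[Si](c1ccccc1)(c1ccccc1)OC/C(C)=C/CC[C@@](C)(O[Si](CC)(CC)CC)[C@@H](O)[C@H]2OC(C)(C)OCC2=O | intermediate
12 | (4R)-4-[(1S,2R,5E)-7-(tert-butyldiphenylsilyloxy)-1,2-dihydroxy-2,6-dimethylhept-5-en-1-yl]-2,2-dimethyl-1,3-dioxan-5-one | CC(C)(C)[Si](c1ccccc1)(c1ccccc1)OC/C(C)=C/CC[C@@](C)(O)[C@@H](O)[C@H]2OC(C)(C)OCC2=O | intermediate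
13 | (4R)-4-{(2R,3R)-3-[(3E)-5-(tert-butyldiphenylsilyloxy)-4-methylpent-3-en-1-yl]-3-methyloxiran-2-yl}-2,2-dimethyl-1,3-dioxan-5-one | CC(C)(C)[Si](c1ccccc1)(c1ccccc1)OC/C(C)=C/CC[C@@]2(C)O[C@@H]2[C@H]3OC(C)(C)OCC3=O | intermediate
14 | (4R)-4-{(2R,3R)-3-[(3E)-5-hydroxy-4-methylpent-3-en-1-yl]-3-methyloxiran-2-yl}-2,2-dimethyl-1,3-dioxan-5-one | OC/C(C)=C/CC[C@@]2(C)O[C@@H]2[C@H]3OC(C)(C)OCC3=O | intermediate
15 | (2E)-2-methyl-5-{(2R,3R)-2-methyl-3-[(4R)-2,2-dimethyl-5-oxo-1,3-dioxan-4-yl]oxiran-2-yl}pent-2-en-1-yl 1H-imidazole-1-carboxylate | O=C(OC/C(C)=C/CC[C@@]1(C)O[C@@H]1[C@H]1OC(C)(C)OCC1=O)n1ccnc1 | intermediate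
16 | lithium C7–C8 enolate of 15 | O=C(OC/C(C)=C/CC[C@@]1(C)O[C@@H]1[C@H]1OC(C)(C)OC=C1O[Li])n1ccnc1 | intermediate (not isolated)
17 | twelve-membered (E)-allyl enol carbonate, (4R,5R,6R) | O=C1OC/C(C)=C/CC[C@@]2(C)O[C@@H]2[C@H]2OC(C)(C)OC=C2O1 | intermediate (key precursor)
18 | (4R,5R,6R,8S)-4,5-epoxy-6,8-(isopropylidenedioxy)germacr-1(10)E-en-7-one | CC1(C)O[C@H]2C/C(C)=C/CC[C@@]3(C)O[C@@H]3[C@@H](O1)C2=O | intermediate (key product)
19 | (4R,5R,6R,8S)-4,5-epoxy-6,8-dihydroxygermacr-1(10)E-en-7-one | O[C@H]1C/C(C)=C/CC[C@@]2(C)O[C@@H]2[C@@H](O)C1=O | intermediate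
20 | tiglic acid | C/C=C(\C)C(=O)O | starting material
21 | (2E)-2-methylbut-2-enoic 2,4,6-trichlorobenzoic anhydride | C/C=C(\C)C(=O)OC(=O)c1c(Cl)cc(Cl)cc1Cl | intermediate (not isolated)
22 | (4R,5R,6R,8S)-4,5-epoxy-6-hydroxy-7-oxogermacr-1(10)E-en-8-yl (2E)-2-methylbut-2-enoate | C/C=C(\C)C(=O)O[C@H]1C/C(C)=C/CC[C@@]2(C)O[C@@H]2[C@@H](O)C1=O | intermediate
23 | (4R,5R,6R,8S)-6-acryloyloxy-4,5-epoxy-7-oxogermacr-1(10)E-en-8-yl (2E)-2-methylbut-2-enoate | C/C=C(\C)C(=O)O[C@H]1C/C(C)=C/CC[C@@]2(C)O[C@@H]2[C@@H](OC(=O)C=C)C1=O | intermediate
24 | (4R,5R,6R,8S)-4,5-epoxy-7-hydroxy-8-tigloyloxygermacra-1(10)E,11(13)-dien-12,6-olide (C7 not assigned) | C/C=C(\C)C(=O)O[C@H]1C/C(C)=C/CC[C@@]2(C)O[C@@H]2[C@H]2OC(=O)C(=C)C12O | intermediate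
25 | 7-O-acetate of 24 | C/C=C(\C)C(=O)O[C@H]1C/C(C)=C/CC[C@@]2(C)O[C@@H]2[C@H]2OC(=O)C(=C)C12OC(C)=O | intermediate (not isolated)
26 | (4R,5R,6S,8S)-13-acetoxy-4,5-epoxy-8-tigloyloxygermacra-1(10)E,7(11)-dien-12,6-olide | C/C=C(\C)C(=O)O[C@H]1C/C(C)=C/CC[C@@]2(C)O[C@@H]2[C@H]2OC(=O)C(COC(C)=O)=C12 | intermediate
27 | CNP0251711.1, (1R,4R,5R,6S,8S,10R)-13-acetoxy-1,10:4,5-diepoxy-8-tigloyloxygermacr-7(11)-en-12,6-olide | C/C=C(\C)C(=O)O[C@H]1C[C@@]2(C)O[C@@H]2CC[C@@]2(C)O[C@@H]2[C@H]2OC(=O)C(COC(C)=O)=C12 | target

## Step count and least certain steps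

Total: 19 steps. Longest linear sequence: 19 steps (1 → 27); compounds 5, 10 and 20 are bought.

**Step 13 (key step).** Several processes could intervene:
- attack of the enolate on C1, which would give the eight-membered ring;
- syn–anti isomerisation of the allyl unit before the ion pair collapses, with loss of the (E)-geometry;
- proton transfer within the ion pair, which would lead to diene formation or to the C6 enolate and epoxide opening;
- closure on the other enolate face.

The fallback sets out from 14 and comes back at 18. The C9 hydroxyl is converted into the methyl carbonate F1 (ClCO2Me, pyridine) and the ketone into the C7=C8 triethylsilyl enol ether F2 (LiN(SiMe3)2, Et3SiCl, THF, −78 °C). Pd2(dba)3 with dppe in warm THF at high dilution then closes the ten-membered ring directly: ionisation of the allyl methyl carbonate releases methoxide, which desilylates the enol ether next to the π-allyl cation. This is the known allylation of silyl enol ethers by allyl carbonates, used as an open-chain cyclisation, not as a contraction.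

**Step 12.** Enolisation towards C6 with opening of the epoxide, intermolecular acylation outrunning the twelve-membered closure, or return of imidazolide onto the enol carbonate could each lower the yield. The fallback sets out from 14 and comes back at 17. The alcohol is made into the 4-nitrophenyl carbonate F3 (4-nitrophenyl chloroformate, pyridine). The ketone is trapped as the trimethylsilyl enol ether F4 (LiN(SiMe3)2 with Me3SiCl present, −78 °C), so the enolate regiochemistry is fixed and checked before ring closure. Slow addition to Bu4N[Ph3SiF2] in THF then frees the enolate without amide base; O-acylation with loss of 4-nitrophenoxide is irreversible.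

**Step 17.** Addition to the ketone may be slow, so that acrylate dimerisation or amine-induced enolisation at C6 takes over. The fallback sets out from 23 and comes back at 24. PhSeLi (THF, −78 °C) adds to the acrylate and the lithium enolate closes onto the C7 ketone, giving the selenide lactone F5. Oxidation with NaIO4 and syn-elimination of the selenoxide gives 24.

**Step 9.** β-Elimination of the activated C5 oxygen towards the ketone, or sluggish activation of the hindered C5 hydroxyl, may compete with closure. The fallback sets out from 12 and comes back at 13. The secondary hydroxyl is sulfonylated selectively at −78 °C (Tf2O, 2,6-di-tert-butylpyridine) to the triflate F6, which is not isolated. The neighbouring tertiary hydroxyl displaces it on warming; the only base is a hindered pyridine, too weak to remove H6, and no phosphorus or azo reagent is involved.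

**Step 14.** Acid may open the 4,5-epoxide, above all by transannular attack of the C1=C10 alkene on C5. The fallback sets out from 18 and comes back at 27, with the order of events changed so that the alkene is gone before acid is used:
- dimethyldioxirane gives the bis-epoxy acetonide F7;
- aqueous acetic acid gives the bis-epoxy diol F8;
- the operations of steps 15 to 18 then give the tiglate F9, the acrylate F10 and the hydroxy lactone F11;
- acetylation of F11 gives 27 through the tertiary acetate F12, which is not isolated.

**Step 19.** Facial selectivity would be poor if the ring populates a conformer with C14 anti to C15. The fallback goes from 26 to 27 and makes no new compound. Substrate control is replaced by reagent control in a Shi epoxidation (fructose-derived chiral ketone, KHSO5, buffered MeCN/water, 0 °C), with the enantiomer of the ketone chosen to deliver oxygen to the required face.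

## Further compounds

F1 | step 13 | methyl carbonate of 14 | COC(=O)OC/C(C)=C/CC[C@@]1(C)O[C@@H]1[C@H]1OC(C)(C)OCC1=O
F2 | step 13 | C7=C8 triethylsilyl enol ether of F1 | COC(=O)OC/C(C)=C/CC[C@@]1(C)O[C@@H]1[C@H]1OC(C)(C)OC=C1O[Si](CC)(CC)CC
F3 | step 12 | 4-nitrophenyl carbonate of 14 | O=C(OC/C(C)=C/CC[C@@]1(C)O[C@@H]1[C@H]1OC(C)(C)OCC1=O)Oc1ccc(cc1)[N+](=O)[O-]
F4 | step 12 | C7=C8 trimethylsilyl enol ether of F3 | O=C(OC/C(C)=C/CC[C@@]1(C)O[C@@H]1[C@H]1OC(C)(C)OC=C1O[Si](C)(C)C)Oc1ccc(cc1)[N+](=O)[O-]
F5 | step 17 | 7-hydroxy-13-(phenylselanyl) lactone from 23 (C7, C11 not assigned) | C/C=C(\C)C(=O)O[C@H]1C/C(C)=C/CC[C@@]2(C)O[C@@H]2[C@H]2OC(=O)C(C[Se]c3ccccc3)C12O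
F6 | step 9 | C5 triflate of 12 (not isolated) | CC(C)(C)[Si](c1ccccc1)(c1ccccc1)OC/C(C)=C/CC[C@@](C)(O)[C@@H](OS(=O)(=O)C(F)(F)F)[C@H]1OC(C)(C)OCC1=O
F7 | step 14 | (1R,4R,5R,6R,8S,10R)-1,10:4,5-diepoxy-6,8-(isopropylidenedioxy)germacran-7-one | CC1(C)O[C@H]2C[C@@]4(C)O[C@@H]4CC[C@@]3(C)O[C@@H]3[C@@H](O1)C2=O
F8 | step 14 | 1,10:4,5-diepoxy-6,8-dihydroxygermacran-7-one | O[C@H]1C[C@@]2(C)O[C@@H]2CC[C@@]2(C)O[C@@H]2[C@@H](O)C1=O
F9 | step 14 | 8-O-tiglate of F8 | C/C=C(\C)C(=O)O[C@H]1C[C@@]2(C)O[C@@H]2CC[C@@]2(C)O[C@@H]2[C@@H](O)C1=O
F10 | step 14 | 6-O-acrylate of F9 | C/C=C(\C)C(=O)O[C@H]1C[C@@]2(C)O[C@@H]2CC[C@@]2(C)O[C@@H]2[C@@H](OC(=O)C=C)C1=O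
F11 | step 14 | 1,10:4,5-diepoxy-7-hydroxy-8-tigloyloxygermacr-11(13)-en-12,6-olide (C7 not assigned) | C/C=C(\C)C(=O)O[C@H]1C[C@@]2(C)O[C@@H]2CC[C@@]2(C)O[C@@H]2[C@H]2OC(=O)C(=C)C12O
F12 | step 14 | 7-O-acetate of F11 (not isolated) | C/C=C(\C)C(=O)O[C@H]1C[C@@]2(C)O[C@@H]2CC[C@@]2(C)O[C@@H]2[C@H]2OC(=O)C(=C)C12OC(C)=O
F0 | step 19 | none | none
A1 | alternative 1 | (2E,6E,9S)-9,12-bis(tert-butyldimethylsilyloxy)-3,7-dimethyldodeca-2,6-dien-10-ynal | O=C/C=C(\C)CC/C=C(\C)C[C@H](O[Si](C)(C)C(C)(C)C)C#CCO[Si](C)(C)C(C)(C)C
A2 | alternative 1 | germacra-1(10)E,4E,7(11)-trien-6,12-olide 8,13-bis(tert-butyldimethylsilyl) ether | CC(C)(C)[Si](C)(C)O[C@H]1C/C(C)=C/CC/C(C)=C/[C@H]2OC(=O)C(CO[Si](C)(C)C(C)(C)C)=C12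
A3 | alternative 2 | thirteen-membered α-(tributylstannyl) allyl ether (C6 silyl ether, C12 4-methoxybenzyl ether; C7=C11 geometry drawn E by choice) | CCCC[Sn](CCCC)(CCCC)[C@H]1C/C(C)=C/CC/C(C)=C/[C@@H](O[Si](C)(C)C(C)(C)C)/C=C(\COCc2ccc(OC)cc2)CO1
A4 | alternative 2 | ten-membered (E,E)-dien-8-ol with C7 2-propenyl branch (C6 silyl ether, C12 4-methoxybenzyl ether) | O[C@H]1C/C(C)=C/CC/C(C)=C/[C@@H](O[Si](C)(C)C(C)(C)C)[C@H]1C(=C)COCc1ccc(OC)cc1
A5 | alternative 3 | 2-(tert-butyldimethylsilyloxy)furan with C8 tiglate, C13 silyl ether and tethered C5 aldehyde (C4 triethylsilyl ether) | C/C=C(\C)C(=O)O[C@@H](C/C(C)=C/CC[C@@](C)(O[Si](CC)(CC)CC)C=O)c1coc(O[Si](C)(C)C(C)(C)C)c1CO[Si](C)(C)C(C)(C)C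
A6 | alternative 3 | ten-membered 5-hydroxy-1(10)-en-6,12-olide (C4 triethylsilyl ether, C13 silyl ether, C8 tiglate) | C/C=C(\C)C(=O)O[C@H]1C/C(C)=C/CC[C@@](C)(O[Si](CC)(CC)CC)[C@@H](O)[C@H]2OC(=O)C(CO[Si](C)(C)C(C)(C)C)=C12
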